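**Retrosynthetic overview**
- The target, 6,7,8-trimethoxy-3-(3,4,5-trimethoxyphenyl)-4H-chromen-4-one, is opened at the C3–C1' (aryl) bond by a retro 1,2-aryl shift. This leads back to the racemic flavanone with the aryl group on C2, as in the isoflavone synthase step of isoflavonoid biosynthesis.
- The flavanone comes from the 2'-hydroxychalcone by oxa-Michael closure (O1–C2). The chalcone comes from a Claisen–Schmidt condensation of 2-hydroxy-3,4,5-trimethoxyacetophenone with 3,4,5-trimethoxybenzaldehyde.
- The acetophenone comes from 2,3,4-trimethoxyphenol by Fries-type ortho C-acetylation, and the phenol from 2,3,4-trimethoxybenzaldehyde by Baeyer–Villiger oxidation.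
- Enabling feature: the O1–C2(Ar)–C3H2–C4(=O) segment of the pyranone ring. C3 is enolisable next to the C4 ketone and can be made electrophilic. C2 carries the para-methoxy-bearing aryl group and the ring oxygen O1, whose lone pair stabilises the cation left on C2 when the aryl moves to C3.
- Ring order: both benzene rings are bought. The pyranone ring is the only ring formed (step 4); the aryl group is then moved from C2 to C3 and the ring brought to the chromone oxidation level in one operation (step 5).

Key step: step 5

Remark: the target has no stereogenic element (planar chromone, freely rotating aryl group), so it is a single achiral compound. The stereocentre of the racemic flavanone is erased in the key step, and no enantiocontrol is needed.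

**Step 1**
Reactants: 1 2,3,4-trimethoxybenzaldehyde
Product: 3 2,3,4-trimethoxyphenol, via aryl formate 2 (not isolated)
Conditions: mCPBA (1.3 equiv), CH2Cl2, 0 °C → rt; aq. NaHCO3 wash; then K2CO3 (cat.), MeOH, rt
Reagents that add atoms: mCPBA, O=C(OO)c1cccc(Cl)c1
Why: Baeyer–Villiger (Dakin-type) oxidation, in which the electron-rich aryl group (ortho- and para-methoxy) migrates in the Criegee adduct in preference to hydride to give the aryl formate, which mild methanolysis cleaves to the phenol.

**Step 2**
Reactants: 3 2,3,4-trimethoxyphenol
Product: 6 1-(2-hydroxy-3,4,5-trimethoxyphenyl)ethan-1-one, via aryl acetate 4 (not isolated), via difluoroboron chelate 5 (not isolated)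
Conditions: AcOH (2 equiv), BF3·OEt2 (3 equiv), 90 °C; then H2O–EtOH, 60 °C
Reagents that add atoms: acetic acid, CC(=O)O
Why: BF3-mediated O-acetylation and Fries-type ortho C-acylation should go to the only free position ortho to the phenol oxygen, because the ortho-hydroxy ketone is drained off as its six-membered O–BF2–O chelate, which the aqueous work-up hydrolyses; BF3 should not cleave the methyl ethers.

**Step 3**
Reactants: 6 1-(2-hydroxy-3,4,5-trimethoxyphenyl)ethan-1-one, 7 3,4,5-trimethoxybenzaldehyde
Product: 8 (E)-1-(2-hydroxy-3,4,5-trimethoxyphenyl)-3-(3,4,5-trimethoxyphenyl)prop-2-en-1-one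
Conditions: KOH (50% aq., 4 equiv), EtOH, 0 °C → rt; then 2 M HCl to pH 3
Reagents that add atoms: none
Why: Claisen–Schmidt condensation, in which the enolate of the methyl ketone adds to the non-enolisable aldehyde and E1cB dehydration should give the conjugated enone as the thermodynamically favoured E isomer.

**Step 4**
Reactants: 8 (E)-1-(2-hydroxy-3,4,5-trimethoxyphenyl)-3-(3,4,5-trimethoxyphenyl)prop-2-en-1-one
Product: 9 racemic 6,7,8-trimethoxy-2-(3,4,5-trimethoxyphenyl)chroman-4-one
Conditions: NaOAc (5 equiv), EtOH–H2O (9:1), reflux
Reagents that add atoms: none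
Why: Chalcone–flavanone isomerisation by 6-endo-trig oxa-Michael addition of the phenol oxygen to the enone β-carbon closes the pyranone ring; the new C2 stereocentre forms as the racemate, which is acceptable because it is destroyed in step 5, and unreacted chalcone can be recycled.

**Step 5**
Reactants: 9 racemic 6,7,8-trimethoxy-2-(3,4,5-trimethoxyphenyl)chroman-4-one
Product: 11 6,7,8-trimethoxy-3-(3,4,5-trimethoxyphenyl)-4H-chromen-4-one, via iodanyl ketone 10 (not isolated)
Conditions: PhI(OH)OTs (1.1 equiv), MeCN, reflux
Reagents that add atoms: none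
Why: Acid-promoted enolisation of the C4 ketone and attack of the C3 enol carbon on iodine(III) should give the α-(phenyl-λ3-iodanyl) ketone 10; as the hypernucleofugal PhI leaves, the 3,4,5-trimethoxyphenyl group on C2 bridges to C3 (phenonium ion), the C3–C(aryl) bond forms, the charge is left on C2 as an oxocarbenium ion stabilised by ring oxygen O1, and loss of the C3 proton gives the C2=C3 bond of the chromen-4-one. The closest known reaction type is the iodine(III)- or thallium(III)-mediated oxidative 2,3-aryl migration of flavanones to isoflavones, the laboratory counterpart of the isoflavone synthase step. No ring is closed: the pyranone ring from step 4 is kept, and the only cyclic species is the transient three-membered phenonium bridge over C2–C3, which opens towards C3. No stereocentre is created in the product; the transient C3 centre of 10 should be set trans to the C2 aryl group by approach of the iodane to the enol face opposite that group, and both centres are then erased. The step needs aryl migration to win over 2,3-dehydrogenation without migration, α-tosyloxylation and ring contraction; this is secured by the high migratory aptitude of the para-methoxy-bearing aryl group, by its antiperiplanar alignment to the C3–I bond in the trans-diaxial conformer of 10, by O1 stabilising the cation at C2, and by the non-nucleophilic solvent (methanol or orthoformate would divert the oxidation to the flavone or to ring-contracted dihydrobenzofuran esters). Chemoselectivity against oxidation of the two trimethoxyarene rings rests on the absence of a free phenol (O1 is already an ether) and on using close to one equivalent of oxidant.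

**Compound list**
1 | 2,3,4-trimethoxybenzaldehyde | COc1ccc(C=O)c(OC)c1OC | starting material
2 | 2,3,4-trimethoxyphenyl formate | COc1ccc(OC=O)c(OC)c1OC | intermediate
3 | 2,3,4-trimethoxyphenol | COc1ccc(O)c(OC)c1OC | intermediate
4 | 2,3,4-trimethoxyphenyl acetate | CC(=O)Oc1ccc(OC)c(OC)c1OC | intermediate
5 | difluoroboron chelate of 1-(2-hydroxy-3,4,5-trimethoxyphenyl)ethan-1-one | CC1=[O+][B-](F)(F)Oc2c(OC)c(OC)c(OC)cc12 | intermediate
6 | 1-(2-hydroxy-3,4,5-trimethoxyphenyl)ethan-1-one | CC(=O)c1cc(OC)c(OC)c(OC)c1O | intermediate
7 | 3,4,5-trimethoxybenzaldehyde | COc1cc(C=O)cc(OC)c1OC | starting material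
8 | (E)-1-(2-hydroxy-3,4,5-trimethoxyphenyl)-3-(3,4,5-trimethoxyphenyl)prop-2-en-1-one | COc1cc(/C=C/C(=O)c2cc(OC)c(OC)c(OC)c2O)cc(OC)c1OC | intermediate
9 | racemic 6,7,8-trimethoxy-2-(3,4,5-trimethoxyphenyl)chroman-4-one | COc1cc(C2CC(=O)c3cc(OC)c(OC)c(OC)c3O2)cc(OC)c1OC | intermediate
10 | trans-6,7,8-trimethoxy-3-[phenyl(tosyloxy)-λ3-iodanyl]-2-(3,4,5-trimethoxyphenyl)chroman-4-one (racemic, one enantiomer drawn) | COc1cc([C@@H]2Oc3c(OC)c(OC)c(OC)cc3C(=O)[C@H]2I(c2ccccc2)OS(=O)(=O)c2ccc(C)cc2)cc(OC)c1OC | intermediate
11 | 6,7,8-trimethoxy-3-(3,4,5-trimethoxyphenyl)-4H-chromen-4-one | COc1cc(-c2coc3c(OC)c(OC)c(OC)cc3c2=O)cc(OC)c1OC | target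

**Totals**
Total step count: 5. Longest linear sequence: 5 steps (1 → 3 → 6 → 8 → 9 → 11); compound 7 is bought.

**Steps most likely to fail**

1. Step 5. The iodine(III) oxidation may take another course: 2,3-dehydrogenation without aryl shift, α-tosyloxylation, electrophilic attack of the iodane on the electron-rich arene rings, or acid-induced ring-opening of the flavanone followed by phenol oxidation. Fallback: the same C3–aryl bond is made by cross-coupling on a preformed chromone. It sets out from 6, which is condensed with DMF dimethyl acetal (toluene, 90 °C) to the enaminone (E)-3-(dimethylamino)-1-(2-hydroxy-3,4,5-trimethoxyphenyl)prop-2-en-1-one F1. Iodine in CHCl3 at rt should then bring about iodocyclisation with loss of dimethylamine to 3-iodo-6,7,8-trimethoxy-4H-chromen-4-one F2. Suzuki–Miyaura coupling of F2 with (3,4,5-trimethoxyphenyl)boronic acid (Pd(dppf)Cl2, Na2CO3, DME–H2O, 80 °C) should return to the route at 11.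

2. Step 2. C-acylation may occur at the other free ring position (para to the 2-methoxy group), the reaction may stall at the O-acetate, or a crowded methoxy group may be cleaved by the Lewis acid. Fallback: the carbonyl carbon is introduced by a formylation that is strictly ortho to the phenol. It sets out from 3, which with MgCl2, Et3N and paraformaldehyde in MeCN at reflux should give 2-hydroxy-3,4,5-trimethoxybenzaldehyde F3. Addition of MeMgBr (2.2 equiv, THF, 0 °C) should give racemic 1-(2-hydroxy-3,4,5-trimethoxyphenyl)ethan-1-ol F4, and benzylic oxidation with MnO2 in CH2Cl2 should return to the route at 6.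

3. Step 4. Ring closure is a reversible oxa-Michael addition, so conversion may stay incomplete and the flavanone may reopen to the chalcone on handling. Fallback: the flavanone is bypassed and the aryl shift is carried out on the open-chain chalcone with the phenol masked. It sets out from 6, which is protected (MOMCl, iPr2NEt, CH2Cl2) as 1-[2-(methoxymethoxy)-3,4,5-trimethoxyphenyl]ethan-1-one F5. Claisen–Schmidt condensation of F5 with 7 (KOH, EtOH) should give (E)-1-[2-(methoxymethoxy)-3,4,5-trimethoxyphenyl]-3-(3,4,5-trimethoxyphenyl)prop-2-en-1-one F6. Oxidative rearrangement with Tl(NO3)3·3H2O in MeOH–HC(OMe)3 at rt should give, by 1,2-aryl shift, racemic 3,3-dimethoxy-1-[2-(methoxymethoxy)-3,4,5-trimethoxyphenyl]-2-(3,4,5-trimethoxyphenyl)propan-1-one F7. Heating F7 in 10% HCl–MeOH should remove the MOM group and cyclise with loss of methanol, returning to the route at 11.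

**Further compounds**
F1 | step 5 | (E)-3-(dimethylamino)-1-(2-hydroxy-3,4,5-trimethoxyphenyl)prop-2-en-1-one | CN(C)/C=C/C(=O)c1cc(OC)c(OC)c(OC)c1O
F2 | step 5 | 3-iodo-6,7,8-trimethoxy-4H-chromen-4-one | COc1cc2c(=O)c(I)coc2c(OC)c1OC
F3 | step 2 | 2-hydroxy-3,4,5-trimethoxybenzaldehyde | COc1cc(C=O)c(O)c(OC)c1OC
F4 | step 2 | racemic 1-(2-hydroxy-3,4,5-trimethoxyphenyl)ethan-1-ol | CC(O)c1cc(OC)c(OC)c(OC)c1O
F5 | step 4 | 1-[2-(methoxymethoxy)-3,4,5-trimethoxyphenyl]ethan-1-one | CC(=O)c1cc(OC)c(OC)c(OC)c1OCOC
F6 | step 4 | (E)-1-[2-(methoxymethoxy)-3,4,5-trimethoxyphenyl]-3-(3,4,5-trimethoxyphenyl)prop-2-en-1-one | COCOc1c(OC)c(OC)c(OC)cc1C(=O)/C=C/c1cc(OC)c(OC)c(OC)c1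
F7 | step 4 | racemic 3,3-dimethoxy-1-[2-(methoxymethoxy)-3,4,5-trimethoxyphenyl]-2-(3,4,5-trimethoxyphenyl)propan-1-one | COCOc1c(OC)c(OC)c(OC)cc1C(=O)C(C(OC)OC)c1cc(OC)c(OC)c(OC)c1
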